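**Plan**
- Retrosynthesis: first remove three benzyl ethers. Then cut O1–C8a and C2–C3 of the 5,7-dihydroxy flavanone (unit 1) together, which gives 4-methoxybenzaldehyde and a 3'-(aroylmethyl) derivative of the 5-hydroxy-7-methoxy flavanone (unit 2, primed locants). Then cut the C4–C4a aryl ketone bond, O1'–C8a', C4'–C4a' and the C2'–C3' aldol bond.
- Forward: the two fluoroaryl bromides come from 2-bromo-1,3-difluoroarenes by displacement of one fluoride with benzyloxide. Then Evans syn-aldol (C2'–C3'), Weinreb amide, aryllithium addition (C4'–C4a'), SNAr closure of ring C of unit 2, allyl to aroylmethyl, a one-flask aldol/SNAr annulation that builds ring C of unit 1, and hydrogenolysis.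
- Enabling feature: the C4 carbonyl of ring C of unit 1 makes C3–H acidic and, standing ortho to C8a of ring A, activates a C8a–F bond for ipso substitution (the fluoride is the helper and is lost in the key step). The C4' carbonyl of unit 2 serves as the chelating anchor.
- Stereochemistry: the target is 2,3-cis in both units, all four centres R. C2'/C3' come from the (R)-oxazolidinone (syn aldol, carried with retention into the cis chromanone). C3 comes from lithium chelation to O4' (attack anti to C2'), and C2 from the (Z)-enolate chair (syn, hence cis).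

Key step: step 12

Remark: locants C2–C8a refer to unit 1 and primed locants to unit 2 in the discussion, whatever the numbering in the systematic names. Compounds 1, 2, 4, 5, 8, 9 and 11 are assumed to be commercial.

**Route**

Step 1
Reactants: 1 4-bromo-3,5-difluoroanisole; 2 benzyl alcohol
Product: 3 1-(benzyloxy)-2-bromo-3-fluoro-5-methoxybenzene
Conditions: 2 (1.05 equiv), NaH, DMF, 0 to 60 °C
Reagents that add atoms: none
Why: Nucleophilic aromatic substitution in which the benzyloxide displaces one of the two equivalent fluorides, each activated inductively by the ortho bromine and the meta fluorine, while the loss of one fluorine and the limited amount of alkoxide hold the reaction at the mono-ether.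

Step 2
Reactants: 4 4-bromo-3,5-difluorophenol; 5 benzyl bromide
Product: 6 5-(benzyloxy)-2-bromo-1,3-difluorobenzene
Conditions: K2CO3, DMF, 23 °C
Reagents that add atoms: none
Why: Williamson ether synthesis of the acidic difluorophenol under mild carbonate conditions, which leave the aryl halides untouched.

Step 3
Reactants: 6 5-(benzyloxy)-2-bromo-1,3-difluorobenzene; 2 benzyl alcohol
Product: 7 1,5-bis(benzyloxy)-2-bromo-3-fluorobenzene
Conditions: 2 (1.05 equiv), NaH, DMF, 0 to 60 °C
Reagents that add atoms: none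
Why: Nucleophilic aromatic substitution of one of the two equivalent fluorides that flank the bromine, exactly as in step 1, so that the position of the bromine between the remaining fluoride and the new benzyloxy group is fixed by the starting material and not by a regioselective halogenation.

Step 4
Reactants: 8 (R)-4-benzyloxazolidin-2-one; 9 pent-4-enoyl chloride
Product: 10 (R)-4-benzyl-3-(pent-4-enoyl)oxazolidin-2-one
Conditions: Et3N, DMAP (cat.), CH2Cl2, 0 to 23 °C
Reagents that add atoms: none
Why: N-acylation of the oxazolidinone by the acid chloride under acyl-transfer catalysis.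

Step 5
Reactants: 10 (R)-4-benzyl-3-(pent-4-enoyl)oxazolidin-2-one; 11 4-methoxybenzaldehyde
Product: 14 (R)-4-benzyl-3-[(2R)-2-[(R)-hydroxy(4-methoxyphenyl)methyl]pent-4-enoyl]oxazolidin-2-one, via dibutylboron (Z)-enolate 12 (not isolated), via dibutylboron aldolate 13 (not isolated)
Conditions: Bu2BOTf, Et3N, CH2Cl2, −78 to 0 °C; 11, −78 to 0 °C; then pH 7 buffer, MeOH, H2O2, 0 °C
Reagents that add atoms: none
Why: Evans syn-aldol reaction in which the (Z)-boron enolate reacts through a Zimmerman–Traxler chair on the face opposite the benzyl group of the (R)-auxiliary, which sets both new centres as the (R,R) syn pair that later becomes the 2',3'-cis chromanone.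

Step 6
Reactants: 14 (R)-4-benzyl-3-[(2R)-2-[(R)-hydroxy(4-methoxyphenyl)methyl]pent-4-enoyl]oxazolidin-2-one
Product: 15 (2R)-2-[(R)-hydroxy(4-methoxyphenyl)methyl]-N-methoxy-N-methylpent-4-enamide
Conditions: MeNH(OMe)·HCl, AlMe3, CH2Cl2, −20 to 0 °C; aq. potassium sodium tartrate
Reagents that add atoms: N,O-dimethylhydroxylamine hydrochloride, CNOC.Cl
Why: Weinreb amide formation by aluminium amide transamidation, which is selective for the exocyclic imide carbonyl of β-hydroxy imides and leaves both stereocentres untouched.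

Step 7
Reactants: 15 (2R)-2-[(R)-hydroxy(4-methoxyphenyl)methyl]-N-methoxy-N-methylpent-4-enamide; 3 1-(benzyloxy)-2-bromo-3-fluoro-5-methoxybenzene
Product: 18 (2R)-1-[2-(benzyloxy)-6-fluoro-4-methoxyphenyl]-2-[(R)-hydroxy(4-methoxyphenyl)methyl]pent-4-en-1-one, via aryllithium 16 (not isolated), via dilithium hemiaminal adduct 17 (not isolated)
Conditions: 3 (2.2 equiv), n-BuLi, THF, −78 °C; 15, −78 to −60 °C; AcOH, −78 °C
Reagents that add atoms: none
Why: Weinreb ketone synthesis in which bromine–lithium exchange gives an ortho-fluoroaryllithium that is stable at −78 °C, one equivalent deprotonates the hydroxyl (an amide aldolate does not undergo retro-aldol cleavage) and the second adds to give a chelated tetrahedral adduct that cannot over-add.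

Step 8
Reactants: 18 (2R)-1-[2-(benzyloxy)-6-fluoro-4-methoxyphenyl]-2-[(R)-hydroxy(4-methoxyphenyl)methyl]pent-4-en-1-one
Product: 20 (2R,3R)-5-(benzyloxy)-7-methoxy-2-(4-methoxyphenyl)-3-(prop-2-en-1-yl)chroman-4-one, via lithium alkoxide 19 (not isolated)
Conditions: LiN(SiMe3)2 (1.0 equiv), THF, −78 °C; DMPU, −78 to 0 °C
Reagents that add atoms: none
Why: Intramolecular nucleophilic aromatic substitution (6-exo addition–elimination) in which the lithium alkoxide attacks the fluorine-bearing carbon ortho to the ketone, the O–C2' bond is not touched so the syn aldol is carried with retention into the 2',3'-cis chromanone, and with one equivalent of base none remains to epimerise C3' once LiF has formed.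

Step 9
Reactants: 20 (2R,3R)-5-(benzyloxy)-7-methoxy-2-(4-methoxyphenyl)-3-(prop-2-en-1-yl)chroman-4-one
Product: 22 2-[(2R,3R)-5-(benzyloxy)-7-methoxy-2-(4-methoxyphenyl)-4-oxochroman-3-yl]acetaldehyde, via vicinal diol 21 (not isolated)
Conditions: OsO4 (cat.), NaIO4, 2,6-lutidine, dioxane–H2O, 23 °C
Reagents that add atoms: osmium tetroxide (catalytic oxygen carrier), O=[Os](=O)(=O)=O; sodium periodate (stoichiometric oxygen source), [Na+].[O-]I(=O)(=O)=O
Why: Lemieux–Johnson oxidative cleavage of the terminal alkene under buffered, near-neutral conditions that leave the electron-rich arenes and the epimerisable C3' centre alone.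

Step 10
Reactants: 22 2-[(2R,3R)-5-(benzyloxy)-7-methoxy-2-(4-methoxyphenyl)-4-oxochroman-3-yl]acetaldehyde; 7 1,5-bis(benzyloxy)-2-bromo-3-fluorobenzene
Product: 24 (2R,3R)-5-(benzyloxy)-3-{2-[2,4-bis(benzyloxy)-6-fluorophenyl]-2-hydroxyethyl}-7-methoxy-2-(4-methoxyphenyl)chroman-4-one (both carbinol epimers), via aryllithium 23 (not isolated)
Conditions: 7 (1.2 equiv), n-BuLi, THF, −78 °C; 22, −78 °C; AcOH
Reagents that add atoms: none
Why: 1,2-Addition of an aryllithium to an aldehyde, which at −78 °C is far faster than attack on the hindered, vinylogous-ester-like chromanone carbonyl, and the new carbinol centre is left uncontrolled because it is oxidised in the next step.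

Step 11
Reactants: 24 (2R,3R)-5-(benzyloxy)-3-{2-[2,4-bis(benzyloxy)-6-fluorophenyl]-2-hydroxyethyl}-7-methoxy-2-(4-methoxyphenyl)chroman-4-one
Product: 25 (2R,3R)-5-(benzyloxy)-3-{2-[2,4-bis(benzyloxy)-6-fluorophenyl]-2-oxoethyl}-7-methoxy-2-(4-methoxyphenyl)chroman-4-one
Conditions: Dess–Martin periodinane, CH2Cl2, 0 to 23 °C
Reagents that add atoms: none
Why: Dess–Martin oxidation of the benzylic alcohol under non-basic conditions, converging both carbinol epimers to one diketone without touching C2' or C3'.

Step 12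
Reactants: 25 (2R,3R)-5-(benzyloxy)-3-{2-[2,4-bis(benzyloxy)-6-fluorophenyl]-2-oxoethyl}-7-methoxy-2-(4-methoxyphenyl)chroman-4-one; 11 4-methoxybenzaldehyde
Product: 28 (2R,3R,2'R,3'R)-5,7,5'-tris(benzyloxy)-7'-methoxy-2,2'-bis(4-methoxyphenyl)-[3,3'-bichromane]-4,4'-dione, via lithium (Z)-enolate 26 (not isolated), via lithium syn-aldolate 27 (not isolated)
Conditions: LiN(i-Pr)2 (1.0 equiv), PhMe–THF, −78 °C; 11, −78 °C; DMPU, −78 to 0 °C; AcOH
Reagents that add atoms: none
Why: Proposed new method: kinetic deprotonation of the C3 methylene of 25 (less hindered than C3'–H, which is pseudo-equatorial and poorly aligned with the C4' carbonyl) gives lithium (Z)-enolate 26, which adds to 11 through a closed Zimmerman–Traxler transition state (C2–C3 bond), and the lithium aldolate 27 then displaces fluoride at C8a by addition–elimination (O1–C8a bond), the ortho C4 carbonyl stabilising the Meisenheimer intermediate and formation of LiF making the step irreversible. The closest known reaction types are the lithium enolate aldol addition of aryl ketones and the intramolecular SNAr O-arylation of β-hydroxy ortho-fluoroaryl ketones to chroman-4-ones, and what is new is their coupling in one flask with 1,4-stereocontrol. Ring C of unit 1 closes in a 6-exo-trig addition–elimination at the aromatic carbon C8a. C2 is set relative to C3 by the (Z)-enolate geometry (syn aldolate, which maps onto the 2,3-cis chromanone because the O1–C2 bond is not touched in the ring closure), and C3 is set relative to C3' by lithium chelation between the enolate oxygen and O4', which holds C4' on the metal-bearing face so that the aldehyde is delivered anti to C2' and its aryl group, whereas the open, non-chelated rotamer would lead to the C3 epimer. The step needs syn over anti selectivity, the chelate over the open rotamer, and ring closure faster than retro-aldol cleavage or C3 epimerisation, and these are served by the weakly coordinating medium during the aldol stage, by the six-membered closure onto an ortho-acyl fluoroarene, and by using no more than one equivalent of base.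

Step 13
Reactants: 28 (2R,3R,2'R,3'R)-5,7,5'-tris(benzyloxy)-7'-methoxy-2,2'-bis(4-methoxyphenyl)-[3,3'-bichromane]-4,4'-dione
Product: 29 (2R,3R,2'R,3'R)-5,7,5'-trihydroxy-7'-methoxy-2,2'-bis(4-methoxyphenyl)-[3,3'-bichromane]-4,4'-dione
Conditions: H2 (1 atm), 10% Pd/C, EtOAc–MeOH, 23 °C
Reagents that add atoms: none
Why: Catalytic hydrogenolysis of the three aryl benzyl ethers under neutral conditions, which are far more labile than the cyclic benzylic C2–O bonds and leave the base- and acid-sensitive cis stereocentres intact.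

**Compound list**
1 | 4-bromo-3,5-difluoroanisole | COc1cc(F)c(Br)c(F)c1 | starting material
2 | benzyl alcohol | OCc1ccccc1 | starting material
3 | 1-(benzyloxy)-2-bromo-3-fluoro-5-methoxybenzene | COc1cc(F)c(Br)c(OCc2ccccc2)c1 | intermediate
4 | 4-bromo-3,5-difluorophenol | Oc1cc(F)c(Br)c(F)c1 | starting material
5 | benzyl bromide | BrCc1ccccc1 | starting material
6 | 5-(benzyloxy)-2-bromo-1,3-difluorobenzene | Fc1cc(OCc2ccccc2)cc(F)c1Br | intermediate
7 | 1,5-bis(benzyloxy)-2-bromo-3-fluorobenzene | Fc1cc(OCc2ccccc2)cc(OCc2ccccc2)c1Br | intermediate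
8 | (R)-4-benzyloxazolidin-2-one | O=C1N[C@H](Cc2ccccc2)CO1 | starting material
9 | pent-4-enoyl chloride | C=CCCC(Cl)=O | starting material
10 | (R)-4-benzyl-3-(pent-4-enoyl)oxazolidin-2-one | C=CCCC(=O)N1[C@H](Cc2ccccc2)COC1=O | intermediate
11 | 4-methoxybenzaldehyde | COc1ccc(C=O)cc1 | starting material
12 | (R)-4-benzyl-3-[(1Z)-1-(dibutylboranyloxy)penta-1,4-dien-1-yl]oxazolidin-2-one (boron enolate of 10) | CCCCB(CCCC)O/C(=C\CC=C)N1[C@H](Cc2ccccc2)COC1=O | intermediate
13 | O-dibutylboranyl derivative of 14 (boron aldolate) | C=CC[C@@H](C(=O)N1[C@H](Cc2ccccc2)COC1=O)[C@@H](OB(CCCC)CCCC)c1ccc(OC)cc1 | intermediate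
14 | (R)-4-benzyl-3-[(2R)-2-[(R)-hydroxy(4-methoxyphenyl)methyl]pent-4-enoyl]oxazolidin-2-one | C=CC[C@@H](C(=O)N1[C@H](Cc2ccccc2)COC1=O)[C@@H](O)c1ccc(OC)cc1 | intermediate
15 | (2R)-2-[(R)-hydroxy(4-methoxyphenyl)methyl]-N-methoxy-N-methylpent-4-enamide | C=CC[C@@H](C(=O)N(C)OC)[C@@H](O)c1ccc(OC)cc1 | intermediate
16 | [2-(benzyloxy)-6-fluoro-4-methoxyphenyl]lithium | COc1cc(F)c([Li])c(OCc2ccccc2)c1 | intermediate
17 | dilithium salt of the tetrahedral adduct of 16 to 15 | C=CC[C@@H](C(O[Li])(N(C)OC)c1c(OCc2ccccc2)cc(OC)cc1F)[C@@H](O[Li])c1ccc(OC)cc1 | intermediate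
18 | (2R)-1-[2-(benzyloxy)-6-fluoro-4-methoxyphenyl]-2-[(R)-hydroxy(4-methoxyphenyl)methyl]pent-4-en-1-one | C=CC[C@@H](C(=O)c1c(OCc2ccccc2)cc(OC)cc1F)[C@@H](O)c1ccc(OC)cc1 | intermediate
19 | lithium alkoxide of 18 | C=CC[C@@H](C(=O)c1c(OCc2ccccc2)cc(OC)cc1F)[C@@H](O[Li])c1ccc(OC)cc1 | intermediate
20 | (2R,3R)-5-(benzyloxy)-7-methoxy-2-(4-methoxyphenyl)-3-(prop-2-en-1-yl)chroman-4-one | C=CC[C@H]1C(=O)c2c(OCc3ccccc3)cc(OC)cc2O[C@H]1c1ccc(OC)cc1 | intermediate
21 | (2R,3R)-5-(benzyloxy)-3-(2,3-dihydroxypropyl)-7-methoxy-2-(4-methoxyphenyl)chroman-4-one (both carbinol epimers) | OCC(O)C[C@H]1C(=O)c2c(OCc3ccccc3)cc(OC)cc2O[C@H]1c1ccc(OC)cc1 | intermediate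
22 | 2-[(2R,3R)-5-(benzyloxy)-7-methoxy-2-(4-methoxyphenyl)-4-oxochroman-3-yl]acetaldehyde | O=CC[C@H]1C(=O)c2c(OCc3ccccc3)cc(OC)cc2O[C@H]1c1ccc(OC)cc1 | intermediate
23 | [2,4-bis(benzyloxy)-6-fluorophenyl]lithium | [Li]c1c(F)cc(OCc2ccccc2)cc1OCc1ccccc1 | intermediate
24 | (2R,3R)-5-(benzyloxy)-3-{2-[2,4-bis(benzyloxy)-6-fluorophenyl]-2-hydroxyethyl}-7-methoxy-2-(4-methoxyphenyl)chroman-4-one (both carbinol epimers) | OC(C[C@H]1C(=O)c2c(OCc3ccccc3)cc(OC)cc2O[C@H]1c1ccc(OC)cc1)c1c(F)cc(OCc2ccccc2)cc1OCc1ccccc1 | intermediate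
25 | (2R,3R)-5-(benzyloxy)-3-{2-[2,4-bis(benzyloxy)-6-fluorophenyl]-2-oxoethyl}-7-methoxy-2-(4-methoxyphenyl)chroman-4-one | O=C(C[C@H]1C(=O)c2c(OCc3ccccc3)cc(OC)cc2O[C@H]1c1ccc(OC)cc1)c1c(F)cc(OCc2ccccc2)cc1OCc1ccccc1 | intermediate
26 | lithium (Z)-enolate of 25 | [Li]O/C(=C\[C@H]1C(=O)c2c(OCc3ccccc3)cc(OC)cc2O[C@H]1c1ccc(OC)cc1)c1c(F)cc(OCc2ccccc2)cc1OCc1ccccc1 | intermediate
27 | lithium syn-aldolate from 26 and 11 | COc1ccc([C@H](O[Li])[C@H](C(=O)c2c(F)cc(OCc3ccccc3)cc2OCc2ccccc2)[C@H]2C(=O)c3c(OCc4ccccc4)cc(OC)cc3O[C@H]2c2ccc(OC)cc2)cc1 | intermediate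
28 | (2R,3R,2'R,3'R)-5,7,5'-tris(benzyloxy)-7'-methoxy-2,2'-bis(4-methoxyphenyl)-[3,3'-bichromane]-4,4'-dione | COc1ccc([C@@H]2Oc3cc(OCc4ccccc4)cc(OCc4ccccc4)c3C(=O)[C@@H]2[C@H]2C(=O)c3c(OCc4ccccc4)cc(OC)cc3O[C@H]2c2ccc(OC)cc2)cc1 | intermediate
29 | (2R,3R,2'R,3'R)-5,7,5'-trihydroxy-7'-methoxy-2,2'-bis(4-methoxyphenyl)-[3,3'-bichromane]-4,4'-dione | COc1ccc([C@@H]2Oc3cc(O)cc(O)c3C(=O)[C@@H]2[C@H]2C(=O)c3c(O)cc(OC)cc3O[C@H]2c2ccc(OC)cc2)cc1 | target

**Count and risks**
Total step count: 13. Longest linear sequence: 10 steps (steps 4 to 13).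

Steps most likely to fail:

1. Step 12 (Proposed new method). What may go wrong: attack on the wrong face of the enolate if the open rotamer competes with the lithium chelate, retro-aldol equilibration of the aldolate before ring closure, and epimerisation at C3 after closure. The fallback sets out from 25 and returns at 28, and separates the two bond formations with known chemistry. Enolisation of 25 with Sn(OTf)2 and N-ethylpiperidine in CH2Cl2 at −78 °C would give the strongly chelating enolate of divalent tin, whose kinetic and irreversible addition to 11 should give the syn β-hydroxy ketone F1, which would be freed from any C3 epimer by chromatography. Ring closure of F1 would then be run separately as in step 8 (LiN(SiMe3)2, THF–DMPU) to give 28.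

2. Step 8. What may go wrong: retro-aldol cleavage or dehydration of the ketone aldolate before substitution, and loss of the cis relation by enolisation. The fallback sets out from 15 and returns at 20, and never exposes the free aldol to stoichiometric base. Silylation of 15 (Et3SiOTf, 2,6-lutidine) would give the silyl ether F2. Addition of aryllithium 16 (1.1 equiv, −78 °C) would give the β-silyloxy ketone F3. Treatment of F3 with Bu4NF in THF at −40 °C would release the alkoxide in low concentration next to the fluoroarene, so that desilylation and ring closure to 20 occur together.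

3. Step 7. What may go wrong: loss of the ortho-fluoroaryllithium by elimination of LiF (aryne formation) before it adds to the hindered, α-branched amide. The fallback sets out from 14 and returns at 18, and replaces the aryllithium by a zinc reagent that is stable at 23 °C. Cleavage of the auxiliary from 14 with LiSEt (THF, 0 °C) would give the thioester F4. Coupling of F4 with the arylzinc chloride F5 (from 3 by n-BuLi at −78 °C, then ZnCl2) under PdCl2(PPh3)2 catalysis in THF–PhMe at 23 °C (Fukuyama-type ketone synthesis) would give 18.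

**Further compounds**
F1 | step 12 | (2R,3R)-5-(benzyloxy)-3-[(2R,3R)-1-[2,4-bis(benzyloxy)-6-fluorophenyl]-3-hydroxy-3-(4-methoxyphenyl)-1-oxopropan-2-yl]-7-methoxy-2-(4-methoxyphenyl)chroman-4-one | COc1ccc([C@H](O)[C@H](C(=O)c2c(F)cc(OCc3ccccc3)cc2OCc2ccccc2)[C@H]2C(=O)c3c(OCc4ccccc4)cc(OC)cc3O[C@H]2c2ccc(OC)cc2)cc1
F2 | step 8 | (2R)-N-methoxy-2-[(R)-(4-methoxyphenyl)(triethylsilyloxy)methyl]-N-methylpent-4-enamide | C=CC[C@@H](C(=O)N(C)OC)[C@@H](O[Si](CC)(CC)CC)c1ccc(OC)cc1
F3 | step 8 | (2R)-1-[2-(benzyloxy)-6-fluoro-4-methoxyphenyl]-2-[(R)-(4-methoxyphenyl)(triethylsilyloxy)methyl]pent-4-en-1-one | C=CC[C@@H](C(=O)c1c(OCc2ccccc2)cc(OC)cc1F)[C@@H](O[Si](CC)(CC)CC)c1ccc(OC)cc1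
F4 | step 7 | S-ethyl (2R)-2-[(R)-hydroxy(4-methoxyphenyl)methyl]pent-4-enethioate | C=CC[C@@H](C(=O)SCC)[C@@H](O)c1ccc(OC)cc1
F5 | step 7 | [2-(benzyloxy)-6-fluoro-4-methoxyphenyl]zinc chloride | COc1cc(F)c([Zn]Cl)c(OCc2ccccc2)c1
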